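**Assumptions.** Carbon numbers are those of the target's geranyllinalool-type chain: C1=C2 vinyl, C3 carbinol, ring C6–C11, O bridging C7 and C10, C14–Br, C15–Cl. The target SMILES corresponds to (3S,6S,7R,10S,11S,14S). (2E,6E)-Farnesol, prenylmagnesium chloride (THF solution) and the D-fructose-derived Shi ketone are taken as commercial. The route is a design from known reaction types and has not been run.

## Retrosynthetic overview

1. The C14-Br/C15-Cl pair comes last, from a (14R)-14,15-epoxide through a bromonium relay (Br⁻ opens the epoxide, the OH is activated, Cl⁻ captures the bromonium) with net inversion at C14.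
2. The 7-oxabicyclo[2.2.1]heptane comes from a biomimetic Lewis-acid cyclisation of a (10S,11S)-10,11-epoxy-geranyllinalool silyl ether. The carbocycle forms first (C6–C11 bond), then the C7 cation is captured by the C10 oxygen to form the ether bridge.
3. The epoxy-tetraene comes from Cu-catalysed prenylation (C12–C13 bond) of an epoxy triflate. The epoxide is set by Sharpless epoxidation of a C12 allylic alcohol, which makes the 10,11-olefin the only one addressable.
4. The C12 alcohol comes from SeO2 oxidation of (S)-nerolidol TES ether, and (S)-nerolidol from (2S,3S)-epoxyfarnesol (Sharpless epoxidation, iodide, Zn) made from farnesol.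

## Route

**Step 1**
Reactants: 1, (2E,6E)-farnesol
Product: 2, (2S,3S)-2,3-epoxyfarnesol
Conditions: Ti(OiPr)4 (10 mol%), L-(+)-DET (12 mol%), t-BuOOH, 4 Å MS, CH2Cl2, −20 °C
Reagents that add atoms: tert-butyl hydroperoxide, CC(C)(C)OO
Why: Sharpless asymmetric epoxidation touches only the allylic-alcohol olefin, and L-(+)-tartrate gives the (2S,3S) epoxide (as for geraniol), which sets the future C3 centre.

**Step 2**
Reactants: 2, (2S,3S)-2,3-epoxyfarnesol
Product: 3, (2R,3S)-2,3-epoxyfarnesyl iodide (same spatial arrangement as 2; the R label is a CIP priority change)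
Conditions: I2, PPh3, imidazole, THF, 0 °C
Reagents that add atoms: iodine, II
Why: Garegg–Samuelsson (Appel-type) iodination of the primary alcohol leaves the trisubstituted epoxide and the olefins alone and breaks no bond to a stereocentre.

**Step 3**
Reactants: 3, (2R,3S)-2,3-epoxyfarnesyl iodide
Product: 4, (3S,6E)-nerolidol
Conditions: Zn dust, AcOH (cat.), EtOH, 40 °C
Reagents that add atoms: none
Why: Zinc insertion into C–I followed by β-alkoxide elimination (reductive epoxide opening) gives the tertiary vinyl carbinol, and the C3–O bond is never broken, so C3 stays S.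

**Step 4**
Reactants: 4, (3S,6E)-nerolidol
Product: 5, (3S,6E)-nerolidol triethylsilyl ether
Conditions: TESOTf, 2,6-lutidine, CH2Cl2, −78 → 0 °C
Reagents that add atoms: triethylsilyl triflate, CC[Si](CC)(CC)OS(=O)(=O)C(F)(F)F
Why: Silylation masks the tertiary allylic alcohol so it cannot ionise or act as a nucleophile in the later Lewis-acid and Tf2O steps.

**Step 5**
Reactants: 5, nerolidol TES ether
Product: 6, (2E,6E,10S)-2,6,10-trimethyl-10-(triethylsilyloxy)dodeca-2,6,11-trien-1-ol (the C12 alcohol)
Conditions: SeO2 (0.3 equiv), t-BuOOH, salicylic acid (cat.), CH2Cl2, rt; then NaBH4, MeOH, 0 °C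
Reagents that add atoms: selenium dioxide, O=[Se]=O (re-oxidised by t-BuOOH, CC(C)(C)OO)
Why: Sharpless–Umbreit allylic oxidation (ene then [2,3]-shift) selects the (E)-methyl of the terminal trisubstituted olefin, and the borohydride quench returns any over-oxidised enal to the alcohol.

**Step 6**
Reactants: 6, the C12 allylic alcohol
Product: 7, [(2S,3S)-2-methyl-3-[(3E,7S)-3,7-dimethyl-7-(triethylsilyloxy)nona-3,8-dien-1-yl]oxiran-2-yl]methanol (10S,11S epoxide)
Conditions: Ti(OiPr)4, L-(+)-DET, t-BuOOH, 4 Å MS, CH2Cl2, −25 °C
Reagents that add atoms: tert-butyl hydroperoxide, CC(C)(C)OO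
Why: Sharpless asymmetric epoxidation is hydroxyl-directed, so only C10=C11 reacts (C6=C7 and the vinyl group are untouched), and L-(+)-tartrate sets C10 and C11 as S,S under reagent control.

**Step 7**
Reactants: 7, the (10S,11S)-epoxy alcohol
Product: 8, the corresponding primary triflate, [(2S,3S)-…oxiran-2-yl]methyl trifluoromethanesulfonate
Conditions: Tf2O, 2,6-lutidine, CH2Cl2, −78 °C; used crude
Reagents that add atoms: triflic anhydride, O=S(=O)(OS(=O)(=O)C(F)(F)F)C(F)(F)F
Why: O-sulfonylation of the primary alcohol gives a leaving group reactive enough for substitution at −78 °C next to the fully substituted epoxide carbon.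

**Step 8**
Reactants: 8, the epoxy triflate; 9, prenylmagnesium chloride
Product: 10, (3S,6E,10S,11S)-10,11-epoxy-10,11-dihydrogeranyllinalool TES ether
Conditions: 9 (3 equiv), CuI (20 mol%), THF, −78 → −40 °C
Reagents that add atoms: prenylmagnesium chloride (9), CC(C)=CC[Mg]Cl
Why: Cu-catalysed Grignard–alkyl triflate cross-coupling forms C12–C13; prenylcopper couples at its unsubstituted terminus and has no E/Z geometry to lose, and the triflate is displaced far faster than the trisubstituted epoxide opens.

**Step 9**
Reactants: 10, the epoxy-tetraene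
Product: 11, triethyl{[(3S)-5-[(1R,2S,3S,4S)-1,3-dimethyl-3-(4-methylpent-3-en-1-yl)-7-oxabicyclo[2.2.1]heptan-2-yl]-3-methylpent-1-en-3-yl]oxy}silane
Conditions: BF3·OEt2 (1.1 equiv), CH2Cl2 (0.01 M), −78 °C, 20 min; Et3N quench
Reagents that add atoms: none
Why: In this cationic epoxy-olefin cyclisation the E-C6=C7 olefin attacks the tertiary epoxide carbon anti through a chair transition state (inversion at C11; C5 chain equatorial, so C6 is S), and the C7 cation is captured across the ring by the C10 oxygen, which fixes C7 as R.

**Step 10**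
Reactants: 11, the oxabicycle with the prenyl side chain
Product: 12, the (14R)-14,15-epoxide (side chain 2-[(2R)-3,3-dimethyloxiran-2-yl]ethyl)
Conditions: D-fructose-derived Shi ketone (30 mol%), Oxone, K2CO3, Bu4NHSO4, MeCN/DMM/aq. borate–EDTA buffer (pH 10.5), 0 °C
Reagents that add atoms: Oxone (potassium peroxymonosulfate), [K+].[O-]S(=O)(=O)OO
Why: Shi asymmetric epoxidation attacks only the electron-rich trisubstituted olefin (the hindered vinyl group is inert), and the D-fructose ketone gives the R epoxide under catalyst control.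

**Step 11**
Reactants: 12, the (14R)-epoxide
Product: 13, the bromohydrin with side chain (3R)-4-bromo-3-hydroxy-4-methylpentyl (Br at C15, OH at C14)
Conditions: MgBr2·OEt2 (2 equiv), Et2O, −20 → 0 °C
Reagents that add atoms: magnesium bromide, Br[Mg]Br
Why: Lewis-acid-assisted epoxide opening puts bromide on the tertiary carbon and leaves the C14–O bond intact (14R); any minor regioisomer (Br at C14 with inversion, OH at C15) leads to the same bromonium ion in step 12.

**Step 12**
Reactants: 13, the bromohydrin
Product: 14, TES ether of the target (side chain (3S)-3-bromo-4-chloro-4-methylpentyl)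
Conditions: Tf2O, 2,6-lutidine, CH2Cl2, −78 °C; then n-Bu4NCl (5 equiv), −78 → −20 °C
Reagents that add atoms: tetrabutylammonium chloride, CCCC[N+](CCCC)(CCCC)CCCC.[Cl-]
Why: By neighbouring-group participation the tertiary bromine displaces the secondary triflate with inversion at C14 to give a bromonium ion, which chloride opens at the tertiary carbon (Markovnikov); the net 1,2-bromine shift gives (14S)-Br and C15–Cl.

**Step 13**
Reactants: 14, TES ether of the target
Product: 15, the target
Conditions: HF·pyridine, pyridine/THF, 0 °C → rt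
Reagents that add atoms: none
Why: Buffered fluoride desilylation frees the tertiary allylic alcohol without base that could eliminate the bromochloride and without acid strong enough to open the bridged ether.

## Compound list

1 | (2E,6E)-farnesol | OC/C=C(C)/CC/C=C(C)/CCC=C(C)C | starting material
2 | (2S,3S)-2,3-epoxyfarnesol | OC[C@@H]1O[C@@]1(C)CC/C=C(C)/CCC=C(C)C | intermediate
3 | (2R,3S)-2,3-epoxyfarnesyl iodide | IC[C@@H]1O[C@@]1(C)CC/C=C(C)/CCC=C(C)C | intermediate
4 | (3S,6E)-nerolidol | C=C[C@@](C)(O)CC/C=C(C)/CCC=C(C)C | intermediate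
5 | (3S,6E)-nerolidol TES ether | C=C[C@@](C)(O[Si](CC)(CC)CC)CC/C=C(C)/CCC=C(C)C | intermediate
6 | (2E,6E,10S)-2,6,10-trimethyl-10-(triethylsilyloxy)dodeca-2,6,11-trien-1-ol | C=C[C@@](C)(O[Si](CC)(CC)CC)CC/C=C(C)/CC/C=C(C)/CO | intermediate
7 | (10S,11S)-10,11-epoxy C12 alcohol | C=C[C@@](C)(O[Si](CC)(CC)CC)CC/C=C(C)/CC[C@@H]1O[C@@]1(C)CO | intermediate
8 | triflate of 7 | C=C[C@@](C)(O[Si](CC)(CC)CC)CC/C=C(C)/CC[C@@H]1O[C@@]1(C)COS(=O)(=O)C(F)(F)F | intermediate
9 | prenylmagnesium chloride | CC(C)=CC[Mg]Cl | starting material
10 | (3S,6E,10S,11S)-10,11-epoxy-10,11-dihydrogeranyllinalool TES ether | C=C[C@@](C)(O[Si](CC)(CC)CC)CC/C=C(C)/CC[C@@H]1O[C@@]1(C)CCC=C(C)C | intermediate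
11 | (1R,2S,3S,4S)-oxabicycle with prenyl side chain, TES ether | C=C[C@@](C)(O[Si](CC)(CC)CC)CC[C@H]1[C@](C)(CCC=C(C)C)[C@@H]2CC[C@@]1(C)O2 | intermediate
12 | (14R)-14,15-epoxide of 11 | C=C[C@@](C)(O[Si](CC)(CC)CC)CC[C@H]1[C@](C)(CC[C@H]3OC3(C)C)[C@@H]2CC[C@@]1(C)O2 | intermediate
13 | (14R)-14-hydroxy-15-bromide (bromohydrin) | C=C[C@@](C)(O[Si](CC)(CC)CC)CC[C@H]1[C@](C)(CC[C@@H](O)C(C)(C)Br)[C@@H]2CC[C@@]1(C)O2 | intermediate
14 | TES ether of the target | C=C[C@@](C)(O[Si](CC)(CC)CC)CC[C@H]1[C@](C)(CC[C@H](Br)C(C)(C)Cl)[C@@H]2CC[C@@]1(C)O2 | intermediate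
15 | (3S)-5-[(1R,2S,3S,4S)-3-[(3S)-3-bromo-4-chloro-4-methylpentyl]-1,3-dimethyl-7-oxabicyclo[2.2.1]heptan-2-yl]-3-methylpent-1-en-3-ol | C=C[C@@](C)(O)CC[C@H]1[C@](C)(CC[C@H](Br)C(C)(C)Cl)[C@@H]2CC[C@@]1(C)O2 | target

## Summary

Total steps: 13. Longest linear sequence: 13 (from farnesol; compound 9 is purchased).

Steps most likely to fail, with fallbacks:

1. **Step 9, cationic cyclisation to the oxabicycle.** Risks are olefinic monocycles from proton loss, hydride-shift ketone, and loss or ionisation of the C3 silyl ether. Fallback: switch to a radical manifold. Cp2TiCl (from Cp2TiCl2/Mn) cyclises 10 to the exocyclic-methylene cyclohexanol (C7=CH2, C10–OH) with the same C6/C10/C11 stereochemistry. The bridge is then closed by transannular oxymercuration–demercuration (Hg(OCOCF3)2, then NaBH4).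

2. **Step 8, Cu-catalysed prenylation of the hindered epoxy triflate.** Risks are γ-coupling (reverse prenyl), epoxide opening and slow substitution. Fallback: use a stabilised carbanion instead. Alkylate lithiated prenyl phenyl sulfone with 8 (or the corresponding iodide), which is α-selective by design, then remove the sulfone reductively (Na/Hg, Na2HPO4, MeOH) to reach 10.

3. **Steps 11–12, stereospecific bromochloride formation.** Risks are semipinacol rearrangement, elimination to allylic halides, capture of the bromonium by the ring ether oxygen, and the secondary-Cl/tertiary-Br regioisomer. Fallback: drop the epoxide relay and add BrCl directly to olefin 11 (NBS, BnEt3N⁺Cl⁻, CH2Cl2, −78 °C; Markovnikov, anti). The two C14 epimers are then separated by HPLC before desilylation.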